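**Plan**

Numbering: decalin C1–C10 (ring A = C1–C5/C10, ring B = C5–C10); C17 = CH3 on C8, C18/C19 = CH3/CH2O on C4, C20 = CH3 on C10, C11–C12 = link, C13–C16 = butenolide; β = face of C20; target = (2R,4S,5S,6S,10S).
Cuts: C9–C11 (side chain off ring B by sp3–sp2 cross-coupling), then C1–C10 and C4–C5 together (ring A off ring B by [4+2]); the butenolide is traced back to a 3-substituted furan.
Enabling feature: ring B (C5–C10), with CH3 on C8 and C10 and oxygen at C6 and latent at C9, is a reduced 2,6-dimethyl-1,4-benzoquinone, and the cis C5–H/C10–CH3 fusion beside quaternary C4 is the imprint of an endo [4+2] across C5=C10.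
Forward: the (Z)-2-silyloxydiene (C1–C4, C18, C19) is made from 4-methylfuran-2(5H)-one; ring A is closed onto the quinone (ring B); then C6 reduction, C8=C9 enol triflate, C9–C11 Negishi coupling, C19 acetate, C2 reduction, furan to butenolide, desilylation.
Stereochemistry: C4, C5 and C10 from the catalyst-controlled endo cycloaddition of the Z diene; C6 by hydride attack on the convex β face; C2 by equatorial hydride attack on the ring-A chair.

Key step: step 5

Assumption: the (R)-diphenylprolinol-derived oxazaborolidinium ion is taken to expose the required face of the quinone C5=C10 bond (quinone bound at the C6 carbonyl, diene entering opposite the shielding phenyl group); if a test run shows the opposite sense, the (S)-catalyst is used and nothing else changes.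

**Route**

Step 1
Reactants: 1 4-methylfuran-2(5H)-one
Product: 2 (2Z)-4-hydroxy-N-methoxy-N,3-dimethylbut-2-enamide
Conditions: MeNH(OMe)·HCl, AlMe3, CH2Cl2, 0 °C to rt; aq. potassium sodium tartrate work-up
Reagents that add atoms: N,O-dimethylhydroxylamine hydrochloride, CNOC.Cl
Why: Aluminium-amide aminolysis of the lactone (Weinreb amide formation) opens the butenolide without touching the C=C bond, so the ring-derived Z geometry (CH2OH cis to the carbonyl) is carried over.

Step 2
Reactants: 2 (2Z)-4-hydroxy-N-methoxy-N,3-dimethylbut-2-enamide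
Product: 3 (2Z)-4-(tert-butyldimethylsilyloxy)-N-methoxy-N,3-dimethylbut-2-enamide
Conditions: TBSCl, imidazole, CH2Cl2, 0 °C to rt (crude 2 used at once)
Reagents that add atoms: tert-butyldimethylsilyl chloride, CC(C)(C)[Si](C)(C)Cl
Why: Routine silylation of the primary allylic alcohol, done immediately so that the (Z)-hydroxy amide cannot relactonise.

Step 3
Reactants: 3 (2Z)-4-(tert-butyldimethylsilyloxy)-N-methoxy-N,3-dimethylbut-2-enamide
Product: 4 (3Z)-5-(tert-butyldimethylsilyloxy)-4-methylpent-3-en-2-one
Conditions: MeMgBr, THF, −78 to 0 °C; aq. NH4Cl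
Reagents that add atoms: methylmagnesium bromide, C[Mg]Br
Why: Weinreb ketone synthesis, in which the chelated tetrahedral adduct stops at the methyl ketone and the β,β-disubstituted double bond resists conjugate addition, so the Z enone should be obtained intact.

Step 4
Reactants: 4 (3Z)-5-(tert-butyldimethylsilyloxy)-4-methylpent-3-en-2-one
Product: 6 (3Z)-5-(tert-butyldimethylsilyloxy)-4-methyl-2-(triisopropylsilyloxy)penta-1,3-diene, via lithium dienolate 5 (not isolated)
Conditions: LiN(i-Pr)2, THF, −78 °C; then i-Pr3SiOTf, −78 to 0 °C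
Reagents that add atoms: triisopropylsilyl trifluoromethanesulfonate, CC(C)[Si](OS(=O)(=O)C(F)(F)F)(C(C)C)C(C)C
Why: Kinetic deprotonation of the acetyl CH3 gives the cross-conjugated enolate, and O-silylation (silyl enol ether formation) then gives the 2-silyloxydiene without any allyl-cation-like species that could scramble the C3=C4 geometry.

Step 5
Reactants: 6 (3Z)-5-(tert-butyldimethylsilyloxy)-4-methyl-2-(triisopropylsilyloxy)penta-1,3-diene; 7 2,6-dimethyl-1,4-benzoquinone
Product: 8 cis-fused enedione adduct (C2=C3 triisopropylsilyl enol ether; 19-OTBS; C6 and C9 ketones; C7=C8)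
Conditions: 20 mol % N-protonated (R)-1-(2-methylphenyl)-3,3-diphenyltetrahydro-1H,3H-pyrrolo[1,2-c][1,3,2]oxazaborole bis(trifluoromethanesulfonyl)imide salt (from the oxazaborolidine and HN(SO2CF3)2 in situ), 6 (1.5 equiv), CH2Cl2, −78 to −40 °C
Reagents that add atoms: none
Why: The quinone binds to boron through its C6 carbonyl (the only one with an α-C–H, at C5, and no flanking methyl groups), and the diene adds in a concerted, asynchronous endo [4+2] cycloaddition; the closest known reaction type is the oxazaborolidinium-catalysed enantioselective Diels–Alder reaction of 2-silyloxy-1,3-dienes with alkyl-1,4-benzoquinones. Ring A closes as a six-membered carbocycle by suprafacial addition of the diene termini across C5=C10 (the two quinone C=C bonds are equivalent by symmetry), forming C1–C10 and C4–C5. Regiochemistry follows from pairing the nucleophilic terminus C1 (pushed by the 2-silyloxy group and the 4,4-dialkyl substitution) with C10, the β-carbon of the complexed C6 carbonyl, so that fully substituted C4 meets unsubstituted C5. The cis C5–H/C10–CH3 fusion is fixed by suprafacial addition to the dienophile, and C4 is set by the endo transition state, in which the inside (Z) substituent CH2OTBS ends cis to H5 and C20 while the outside methyl becomes C18 (α). The absolute configuration of all three centres comes from the catalyst, whose carbinol phenyl group shields one face of the bound C5=C10 bond. The step needs endo, C1-to-C10 and facial selectivity, secured respectively by Lewis-acid complexation of the quinone, by the C6 binding site together with the diene polarisation, and by the Z geometry of 6 plus the chiral cation.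

Step 6
Reactants: 8 cis-fused enedione adduct
Product: 9 6α-hydroxy enone
Conditions: NaBH4, CeCl3·7H2O, MeOH/CH2Cl2, −78 °C
Reagents that add atoms: none
Why: Luche 1,2-reduction should select the C6 carbonyl (flanked by C5–H and C7–H) over C9 (flanked by quaternary C10 and C8–CH3), and hydride should enter from the convex β face (side of H5 and C20), placing 6-OH α.

Step 7
Reactants: 9 6α-hydroxy enone
Product: 10 6α-triisopropylsilyloxy enone
Conditions: i-Pr3SiOTf, 2,6-lutidine, CH2Cl2, −78 to 0 °C
Reagents that add atoms: triisopropylsilyl trifluoromethanesulfonate, CC(C)[Si](OS(=O)(=O)C(F)(F)F)(C(C)C)C(C)C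
Why: Silyl triflate with a hindered base silylates the hindered secondary allylic alcohol, and the secondary TIPS ether is chosen because it outlasts the later removal of the primary TBS ether.

Step 8
Reactants: 10 6α-triisopropylsilyloxy enone
Product: 12 C9 enol triflate with C8=C9, via lithium C8=C9 enolate 11 (not isolated)
Conditions: LiBH(s-Bu)3, THF, −78 °C; then PhNTf2, −78 to 0 °C
Reagents that add atoms: N-phenylbis(trifluoromethanesulfonimide), O=S(=O)(N(c1ccccc1)S(=O)(=O)C(F)(F)F)C(F)(F)F
Why: Conjugate hydride reduction of the β-unsubstituted, α-methyl enone (1,2-attack at the hindered C9 carbonyl being disfavoured) gives the C8=C9 enolate regiospecifically, and O-triflation traps it as the tetrasubstituted enol triflate.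

Step 9
Reactants: 13 2-(furan-3-yl)ethanol
Product: 14 3-(2-iodoethyl)furan
Conditions: I2, PPh3, imidazole, CH2Cl2, 0 °C to rt
Reagents that add atoms: iodine, II
Why: Appel iodination of a primary alcohol under neutral conditions that the furan tolerates.

Step 10
Reactants: 12 C9 enol triflate; 14 3-(2-iodoethyl)furan
Product: 16 C9–C11 coupled furan, via 2-(furan-3-yl)ethylzinc iodide 15 (not isolated)
Conditions: 14, Zn dust (activated with 1,2-dibromoethane and Me3SiCl), THF, 40 °C; then 12, PdCl2(dppf) (5 mol %; dppf = 1,1'-bis(diphenylphosphino)ferrocene), THF/N,N-dimethylacetamide, 60 °C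
Reagents that add atoms: none
Why: Negishi sp3–sp2 coupling forms C9–C11; the wide-bite-angle diphosphine favours reductive elimination over β-hydride elimination, and the alkylzinc iodide leaves silyl ethers, silyl enol ether and furan alone.

Step 11
Reactants: 16 C9–C11 coupled furan
Product: 17 19-hydroxy 2-ketone (6-OTIPS retained)
Conditions: HF·pyridine, pyridine, THF, 0 °C to rt (monitored)
Reagents that add atoms: none
Why: Fluoride-mediated desilylation should cleave the silyl enol ether (to the C2 ketone) and the primary TBS ether much faster than the hindered secondary TIPS ether at C6.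

Step 12
Reactants: 17 19-hydroxy 2-ketone
Product: 18 19-acetoxy 2-ketone
Conditions: Ac2O, pyridine, 4-(dimethylamino)pyridine (cat.), CH2Cl2, 0 °C to rt
Reagents that add atoms: acetic anhydride, CC(=O)OC(C)=O
Why: Standard acylation of the only free hydroxyl, which also drains any C19-to-C2 hemiketal back to the open keto acetate.

Step 13
Reactants: 18 19-acetoxy 2-ketone
Product: 19 19-acetoxy 2α-alcohol
Conditions: LiBH(s-Bu)3 (1.2 equiv), THF, −78 °C; pH 7 buffer work-up
Reagents that add atoms: none
Why: The bulky trialkylborohydride reduces the ketone far faster than the acetate and should attack C2 equatorially from the β face of the ring-A chair in which C6–OTIPS is equatorial on ring B, because the α-axial approach is blocked by the syn-axial C18 methyl and C10–C9 bond, giving 2α-OH.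

Step 14
Reactants: 19 19-acetoxy 2α-alcohol
Product: 21 6-O-triisopropylsilyl ether of the target, via 16-hydroxybutenolide 20 (not isolated)
Conditions: O2, visible light, 5,10,15,20-tetraphenylporphyrin (cat.), i-Pr2NEt, CH2Cl2, −78 °C; then solvent switch, NaBH4, EtOH, 0 °C; 1 M HCl work-up
Reagents that add atoms: dioxygen, O=O
Why: [4+2] addition of singlet oxygen to the furan followed by Kornblum–DeLaMare-type fragmentation (the hindered amine removes the endoperoxide hydrogen at C15, remote from the side chain) gives the 16-hydroxy-15,16-olide, whose open aldehyde form is reduced by NaBH4 and relactonises to the β-substituted butenolide; the hindered tetrasubstituted C8=C9 alkene is expected to react with singlet oxygen far more slowly than the furan.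

Step 15
Reactants: 21 6-O-triisopropylsilyl ether of the target
Product: 22 CNP0201970.1 (target)
Conditions: HF·pyridine, THF, 0 °C to rt
Reagents that add atoms: none
Why: Fluoride-mediated cleavage of the secondary silyl ether under mildly acidic conditions leaves the acetate, the butenolide and all stereocentres untouched.

**Compound list**

1 | 4-methylfuran-2(5H)-one | CC1=CC(=O)OC1 | starting material
2 | (2Z)-4-hydroxy-N-methoxy-N,3-dimethylbut-2-enamide | CON(C)C(=O)/C=C(/C)CO | intermediate
3 | (2Z)-4-(tert-butyldimethylsilyloxy)-N-methoxy-N,3-dimethylbut-2-enamide | CON(C)C(=O)/C=C(/C)CO[Si](C)(C)C(C)(C)C | intermediate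
4 | (3Z)-5-(tert-butyldimethylsilyloxy)-4-methylpent-3-en-2-one | CC(=O)/C=C(/C)CO[Si](C)(C)C(C)(C)C | intermediate
5 | lithium (3Z)-5-(tert-butyldimethylsilyloxy)-4-methylpenta-1,3-dien-2-olate | [Li+].[O-]C(=C)/C=C(/C)CO[Si](C)(C)C(C)(C)C | intermediate
6 | (3Z)-5-(tert-butyldimethylsilyloxy)-4-methyl-2-(triisopropylsilyloxy)penta-1,3-diene | C=C(O[Si](C(C)C)(C(C)C)C(C)C)/C=C(/C)CO[Si](C)(C)C(C)(C)C | intermediate
7 | 2,6-dimethyl-1,4-benzoquinone | CC1=CC(=O)C=C(C)C1=O | starting material
8 | cis-fused adduct: C2=C3 triisopropylsilyl enol ether, 4β-CH2OTBS (C19), 4α-CH3 (C18), 5β-H, 10β-CH3 (C20), C6 and C9 ketones, C7=C8 with 8-CH3 | CC(C)(C)[Si](C)(C)OC[C@@]1(C)C=C(O[Si](C(C)C)(C(C)C)C(C)C)C[C@]2(C)C(=O)C(C)=CC(=O)[C@H]12 | intermediate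
9 | 6α-hydroxy enone (as 8, C6 ketone reduced to 6α-OH) | CC(C)(C)[Si](C)(C)OC[C@@]1(C)C=C(O[Si](C(C)C)(C(C)C)C(C)C)C[C@]2(C)C(=O)C(C)=C[C@H](O)[C@H]12 | intermediate
10 | 6α-triisopropylsilyloxy enone | CC(C)(C)[Si](C)(C)OC[C@@]1(C)C=C(O[Si](C(C)C)(C(C)C)C(C)C)C[C@]2(C)C(=O)C(C)=C[C@H](O[Si](C(C)C)(C(C)C)C(C)C)[C@H]12 | intermediate
11 | lithium C8=C9 enolate of the 7,8-dihydro ketone | [Li+].CC(C)(C)[Si](C)(C)OC[C@@]1(C)C=C(O[Si](C(C)C)(C(C)C)C(C)C)C[C@]2(C)C([O-])=C(C)C[C@H](O[Si](C(C)C)(C(C)C)C(C)C)[C@H]12 | intermediate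
12 | C9 enol triflate with C8=C9 (2-TIPS enol ether, 6α-OTIPS, 19-OTBS) | CC(C)(C)[Si](C)(C)OC[C@@]1(C)C=C(O[Si](C(C)C)(C(C)C)C(C)C)C[C@]2(C)C(OS(=O)(=O)C(F)(F)F)=C(C)C[C@H](O[Si](C(C)C)(C(C)C)C(C)C)[C@H]12 | intermediate
13 | 2-(furan-3-yl)ethanol | OCCc1ccoc1 | starting material
14 | 3-(2-iodoethyl)furan | ICCc1ccoc1 | intermediate
15 | 2-(furan-3-yl)ethylzinc iodide | I[Zn]CCc1ccoc1 | intermediate
16 | C9–C11 coupled furan (2-TIPS enol ether, 6α-OTIPS, 19-OTBS, C8=C9, 9-[2-(furan-3-yl)ethyl]) | CC(C)(C)[Si](C)(C)OC[C@@]1(C)C=C(O[Si](C(C)C)(C(C)C)C(C)C)C[C@]2(C)C(CCc3ccoc3)=C(C)C[C@H](O[Si](C(C)C)(C(C)C)C(C)C)[C@H]12 | intermediate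
17 | 19-hydroxy 2-ketone (6α-OTIPS) | OC[C@@]1(C)CC(=O)C[C@]2(C)C(CCc3ccoc3)=C(C)C[C@H](O[Si](C(C)C)(C(C)C)C(C)C)[C@H]12 | intermediate
18 | 19-acetoxy 2-ketone (6α-OTIPS) | CC(=O)OC[C@@]1(C)CC(=O)C[C@]2(C)C(CCc3ccoc3)=C(C)C[C@H](O[Si](C(C)C)(C(C)C)C(C)C)[C@H]12 | intermediate
19 | 19-acetoxy 2α-alcohol (6α-OTIPS, furan) | CC(=O)OC[C@@]1(C)C[C@H](O)C[C@]2(C)C(CCc3ccoc3)=C(C)C[C@H](O[Si](C(C)C)(C(C)C)C(C)C)[C@H]12 | intermediate
20 | 16-hydroxy-15,16-olide (γ-hydroxybutenolide, C16 epimers) | CC(=O)OC[C@@]1(C)C[C@H](O)C[C@]2(C)C(CCC3=CC(=O)OC3O)=C(C)C[C@H](O[Si](C(C)C)(C(C)C)C(C)C)[C@H]12 | intermediate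
21 | 6-O-triisopropylsilyl ether of the target | CC(=O)OC[C@@]1(C)C[C@H](O)C[C@]2(C)C(CCC3=CC(=O)OC3)=C(C)C[C@H](O[Si](C(C)C)(C(C)C)C(C)C)[C@H]12 | intermediate
22 | CNP0201970.1: (2R,4S,5S,6S,10S)-19-acetoxy-2α,6α-dihydroxy-5β-H Δ8 decalin with 9-[2-(5-oxo-2,5-dihydrofuran-3-yl)ethyl] | CC(=O)OC[C@@]1(C)C[C@H](O)C[C@]2(C)C(CCC3=CC(=O)OC3)=C(C)C[C@H](O)[C@H]12 | target

**Count and risks**

Total steps: 15. Longest linear sequence: 14 steps (steps 1–8 and 10–15, from 1 to 22); step 9 makes the side-chain fragment.

Steps most likely to fail: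

1. Step 5. With the (Z)-4,4-disubstituted diene the cycloaddition may be slow, so that acid-induced loss of the silyl enol ether or a stepwise Mukaiyama–Michael pathway competes and catalyst control over the quinone face erodes. Fallback: resolution instead of asymmetric catalysis, setting out from 6 and 7 and returning at 9. The cycloaddition is run with stoichiometric EtAlCl2 (CH2Cl2, −78 °C), which keeps the C6-carbonyl-directed regiochemistry and the endo preference and should give the racemic adduct F1. Luche reduction as in step 6 gives the racemic allylic alcohol F2. Esterification with (S)-2-methoxy-2-phenylacetic acid (N,N'-dicyclohexylcarbodiimide, 4-(dimethylamino)pyridine, CH2Cl2, 0 °C) gives the diastereomeric esters, the (S)-2-methoxy-2-phenylacetate of 9 F3 and the (S)-2-methoxy-2-phenylacetate of the enantiomer of 9 F4, which are separated by chromatography and also allow the C6 configuration to be assigned by NMR. Methanolysis of F3 (K2CO3, MeOH, 0 °C) returns 9.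

2. Step 13. The cis-decalin may react through its other ring-flip conformer, in which equatorial hydride attack comes from the α face, so facial selectivity at C2 could be poor or reversed. Fallback: substrate-directed delivery, setting out from 17 and returning at 19. Me4NBH(OAc)3 in MeCN/AcOH (−20 °C) binds the free C19 hydroxyl and should transfer hydride intramolecularly to the β face of C2 (the face of C19), which is favoured in exactly the conformer that defeats the main step; this gives the 2α,19-diol F5. AcCl with 2,4,6-collidine (CH2Cl2, −78 °C) then acetylates the primary hydroxyl selectively to give 19.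

3. Step 10. Transmetalation and reductive elimination at the tetrasubstituted enol triflate beside quaternary C10 may be slow, so that reduction of the triflate or β-hydride elimination of the alkylpalladium takes over. Fallback: B-alkyl Suzuki–Miyaura coupling, setting out from 12 and 14 and returning at 16. Lithium–iodine exchange on 14 (t-BuLi, Et2O, −78 °C) gives 2-(furan-3-yl)ethyllithium F6, which is trapped with 9-methoxy-9-borabicyclo[3.3.1]nonane to give the lithium borate F7. F7 is coupled directly with 12 (PdCl2(dppf), K3PO4, DMF/THF, rt to 50 °C) to give 16.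

**Further compounds**

F1 | step 5 | racemic cis-fused adduct (8 and its enantiomer) | CC(C)(C)[Si](C)(C)OC[C@@]1(C)C=C(O[Si](C(C)C)(C(C)C)C(C)C)C[C@]2(C)C(=O)C(C)=CC(=O)[C@H]12.CC(C)(C)[Si](C)(C)OC[C@]1(C)C=C(O[Si](C(C)C)(C(C)C)C(C)C)C[C@@]2(C)C(=O)C(C)=CC(=O)[C@@H]12
F2 | step 5 | racemic 6-hydroxy enone (9 and its enantiomer) | CC(C)(C)[Si](C)(C)OC[C@@]1(C)C=C(O[Si](C(C)C)(C(C)C)C(C)C)C[C@]2(C)C(=O)C(C)=C[C@H](O)[C@H]12.CC(C)(C)[Si](C)(C)OC[C@]1(C)C=C(O[Si](C(C)C)(C(C)C)C(C)C)C[C@@]2(C)C(=O)C(C)=C[C@@H](O)[C@@H]12
F3 | step 5 | (S)-2-methoxy-2-phenylacetate of 9 | CC(C)(C)[Si](C)(C)OC[C@@]1(C)C=C(O[Si](C(C)C)(C(C)C)C(C)C)C[C@]2(C)C(=O)C(C)=C[C@H](OC(=O)[C@@H](OC)c3ccccc3)[C@H]12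
F4 | step 5 | (S)-2-methoxy-2-phenylacetate of the enantiomer of 9 | CC(C)(C)[Si](C)(C)OC[C@]1(C)C=C(O[Si](C(C)C)(C(C)C)C(C)C)C[C@@]2(C)C(=O)C(C)=C[C@@H](OC(=O)[C@@H](OC)c3ccccc3)[C@@H]12
F5 | step 13 | 2α,19-diol (6α-OTIPS, furan) | OC[C@@]1(C)C[C@H](O)C[C@]2(C)C(CCc3ccoc3)=C(C)C[C@H](O[Si](C(C)C)(C(C)C)C(C)C)[C@H]12
F6 | step 10 | 2-(furan-3-yl)ethyllithium | [Li]CCc1ccoc1
F7 | step 10 | lithium 9-[2-(furan-3-yl)ethyl]-9-methoxy-9-boranuidabicyclo[3.3.1]nonane | [Li+].CO[B-]1(CCc2ccoc2)C2CCCC1CCC2
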